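All runs stem from a simulated flask for an exercise, noise included.

By 20.0 h L in the ochre run has stopped rising: it reads 39.3 % of the charge then and 39.2 % at 40.0 h, with 53.8 % still solid as Z.

| flask | Z | J | E | remark | time |
|---|---|---|---|---|---|
| green | 0.025 M | 0.50 mM | 0.24 mM | run made earlier |  |
| ochre | 0.10 M | 0.50 mM | 0.24 mM | run made earlier |  |
| flask | 0.050 M | 0.50 mM | 0.24 mM |  | 50 h |

| run | time / h | G / % | L / % | Z / % | D / % | Q / % |
|---|---|---|---|---|---|---|
| green | 6.00 | 0.9 | 97.1 | 0.2 | 0.3 | 1.7 |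
| green | 12.0 | 0 | 94.8 | 0 | 0.2 | 5.0 |
| green | 20.0 | 0.6 | 92.5 | 0 | 0.5 | 7.3 |
| green | 25.0 | 0.6 | 89.3 | 0 | 0 | 9.6 |
| green | 30.0 | 0 | 87.0 | 0 | 1.1 | 11.7 |
| green | 40.0 | 1.1 | 83.7 | 0.1 | 0 | 16.8 |
| ochre | 6.00 | 0.4 | 32.5 | 66.7 | 0 | 1.4 |
| ochre | 12.0 | 0.1 | 38.7 | 60.0 | 0.2 | 1.1 |
| ochre | 20.0 | 0.5 | 39.3 | 57.2 | 0.1 | 3.1 |
| ochre | 25.0 | 0 | 39.2 | 57.1 | 0.4 | 4.9 |
| ochre | 30.0 | 0 | 39.4 | 55.6 | 0 | 5.0 |
| ochre | 40.0 | 0.1 | 39.2 | 53.8 | 0.2 | 6.6 |

(readings scatter by 0.5 percentage points)
- given per volume of solution although it is solid: Z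
- the analysis behind the earlier runs scatters by 0.5 percentage points, standard deviation
- at the start none of Z is in solution
- L means what is dissolved; the solid is not counted in it
1. the species that holds most of what was charged as Z, at 50 h (G / L / D / Q)
2. the largest share itself, whichever of these holds it, in percent of the Z charged

1. We read a ceiling on [L] from the ochre run, while solid Z stands in it: [L] = 39.2 mM, a reading with its scatter.

2. For this flask that ceiling is 78.4 % of the charge. This is the ceiling share, [L] at the ceiling divided by the Z charged.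

3. Low extreme: solid remains, so L sits at the ceiling share and Q comes on top. The ochre run makes Q at about 0.165 mM/h, which gives 16.5 % of this charge by 50 h.

4. High extreme: no solid remains, so L is the charge minus Q. That needs [L] = 41.8 mM, more than the ceiling allows.

5. So we place the flask at the low extreme, since ceiling share and Q together make 94.9 %, less than the whole charge. We commit to L at 78.4 %, more than Q.

The forecast says L at 78.3 %, on the ground that “L is still about 39 mM”.

The flask gives L at 78.7 %, with Q at 16.9 %.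

    L + J ⇌ G (K = 37.0 /M, k = 18.0 /M/h)
    G → D (k = 150 /h)
    D → J + Q (k = 73.0 /h)
    J + E → X (k = 21000 /M/h)
    Z ⇌ L, rate k5*(cs5 - [L]) while solid is left; crystals form when [L] > cs5 (solubility = 40.0 mM, k = 0.290 /h)

The ceiling share carries to a further flask with 0.085 M of Z: 46.1 % reckoned, 46.3 % of L simulated. The answer changes in another neighbour flask, charged with 0.0020 M of J: at 50.0 h Q reaches 75.5 %, Z is 0 %, and L stands at 24.4 %, below the ceiling share, and Q holds most. This flask has not come to rest at 50 h, with Z at 4.36 %. By 500 h this flask has Z at 0 % and Q at 89.7 %, and its L has fallen 68 percentage points to 10.3 %.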